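The runs are simulated for an exercise; the scatter is artificial.

| flask | substrate | free catalyst | temperature | remark | time |
|---|---|---|---|---|---|
| violet | 1.5 M | 5 mol% | 25 °C | the very flask that is asked about, followed so far |  |
| amber | 1.5 M | 5 mol% | 20 °C | run made earlier |  |
| flask | 1.5 M | 5 mol% | 25 °C |  | 1.0 h |

- violet (time / min: target / %, substrate / %): 5.00: 11.7, 27.4; 12.0: 24.9, 8.4; 25.0: 32.1, 1.0; 40.0: 34.6, 0.5
- amber (time / min: target / %, substrate / %): 5.00: 5.3, 41.4; 12.0: 15.1, 19.9; 25.0: 26.9, 6.4; 40.0: 31.5, 1.9

(scatter of a reading: 0.5 percentage points)

- dawn: change nothing and wait 30 min more
- summer: at 1.0 h raise the temperature by 25 K, then wait 30 min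
- noon: at 1.0 h add free catalyst, 100% of the amount charged, then wait 30 min
- midnight: at 1.0 h take out 90% of the target then present, then wait 30 min

* target, in percent of the substrate first charged, at 1.0 h
* what to do for the largest gain in target; "none" if nothing gains more than 2 percentage points (dawn / summer / noon / midnight / none)
* target present, with what was taken out counted in, in percent of the substrate first charged, after noon
* target present, with what was taken out counted in, in percent of the substrate first charged, after midnight

- percent here means substrate units held: one homo dimer counts as two
- removed target is counted in
- steps thought possible: substrate -> intermediate; free catalyst + intermediate -> free catalyst + target; free catalyst -> spent catalyst; 2 substrate -> homo dimer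
- additions bring no volume worth counting

**Amounts made.** I began with the substrate charged to violet, which goes two ways, to intermediate and to homo dimer. I read its fall as 0.259 min⁻¹ over the first stretch and 0.169 min⁻¹ over the next, with mean fractions standing of 0.561 and 0.161. So the fall had a steady part, 0.133 min⁻¹, and a part of 0.225 min⁻¹ per unit fraction. Integrated, this sent 0.585 of the charge to intermediate.

**Catalyst clock.** Violet's target rate decayed at 0.0858 min⁻¹, which I took as free catalyst turning into spent catalyst. That left 0.582% of the free catalyst at 1.0 h. I reckoned a further tail after that time of 0.18 percentage points, and target at 1.0 h of 35.4%. I reckoned intermediate left at 0.231 of the charge.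

**The exposure.** I took the use of intermediate as pseudo-first-order in intermediate, its constant proportional to free catalyst at that moment. Midway between violet's first two readings I reckoned 0.267 of the charge standing as intermediate. Target's rise there, wound back along the clock, gave a starting constant of 0.146 min⁻¹. Divided by the clock's decay this made 1.71, which I call a charge's exposure, the time integral of that constant over the whole life of a fresh charge.

**Four settings.** Waiting gave the tail, below the margin of 2 points. Heat got the same tail from me, with free catalyst at 0.582%. Removing target touched no step that uses it, so midnight stood at 35.6%. A fresh charge meets the standing intermediate, and 30 min of its life gave 1.58 of exposure. That gained 18 points, reaching 53.7%, so I chose noon.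

**Forecast, result.** The forecast said 35.2%, noon, 54.5% after noon, above my figure, and 35.4% after midnight, on the ground that “the catalyst is dying”. Violet gave 34.8% and noon, with 50.1% after noon and 34.9% after midnight. The gains were 0.048 points for dawn, 0.025 points for summer, 15 points for noon and 0.048 points for midnight.

    substrate → intermediate (k = 0.120 min⁻¹, Ea = 95.0 kJ mol⁻¹)
    free catalyst + intermediate → free catalyst + target (k = 3.00 M⁻¹ min⁻¹, Ea = 67.0 kJ mol⁻¹)
    free catalyst → spent catalyst (k = 0.110 min⁻¹, Ea = 89.0 kJ mol⁻¹)
    2 substrate → homo dimer (k = 0.0890 M⁻¹ min⁻¹, Ea = 66.0 kJ mol⁻¹)
    (constants at 25 °C)

**The neighbour.** Violet's noon gain of 15 points stood beside my 18 points. On its 17.8% intermediate that gain meant an exposure of 1.98, against my 1.58. A neighbour of violet held 0.90 M substrate at the same loading, so I scaled both the exposure and the dimer part by 0.600. Its exposure became 1.02, and 0.690 of its charge went to intermediate. Violet's own charge had used 0.545 of its exposure, and I gave the neighbour that share. That reckoned 29.4% target and 39.6% intermediate. The neighbour held 30.7% target and 32.8% intermediate at 60.0 min.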